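**Plan**

1. Retrosynthesis (daucane numbering): the C6 ester C–O bond, the exocyclic C8=C14 bond and the C9–O/C10–O bonds are cut first (acylation, methylenation, osmylation of a C9=C10 enone). The C1–C5 bond of the hydroazulene is then undone as a 1,2-shift, which gives a cis-decalin; the decalin is cut at C4–C5 (aldol) and C1–C10 (Michael addition).
2. Forward: ring B (six-membered) is the ring of (+)-dihydrocarvone, ring A (six-membered) is annulated with methyl vinyl ketone, and the key step contracts ring B to the cyclopentane and expands ring A to the cycloheptane in one shift.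
3. Enabling feature: in the cis-decalin 5β,6β,7β-triol 6-mesylate the equatorial C6–O bond of chair ring B is antiperiplanar to the C5–C10 ring-fusion bond, and the angular C5 carbinol pushes that bond over to C6.
4. Stereochemistry: the quaternary carbon comes from an auxiliary- and substrate-controlled Michael addition (the carvone stereocentre is then erased); the cis ring fusion from the aldol; C6/C7 of the decalin from hydroxyl-directed osmylation; the ring-fusion CH from inversion in the shift; the C6 carbinol of the daucane from hydroxyl-directed hydride delivery; the 9,10-diol from osmylation anti to the angular methyl.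

Key step: step 7

Remark on numbering: decalins carry eudesmane numbers (C10 bears the angular CH3, C5 is the other ring-fusion carbon, ring A = C1–C5 and C10, ring B = C5–C10, β = face of the C10 methyl). Hydroazulenes carry daucane numbers (C1 quaternary, C4 isopropyl carbinol, C5 ring-fusion CH, C6–C10 in the seven-membered ring). In the shift, decalin C10, C5, C6, C7 become daucane C1, C6, C5, C4.

Assumption: commercial (+)-dihydrocarvone is a mixture of C2 epimers; both give the same enamine in step 1, so the mixture is used as such.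

**Step 1**
Reactants: 1 (+)-dihydrocarvone; 2 (S)-1-phenylethylamine; 3 methyl vinyl ketone
Product: 6 (2R,5R)-2-methyl-2-(3-oxobutyl)-5-(prop-1-en-2-yl)cyclohexan-1-one, via imine 4 (not isolated), via keto imine 5 (not isolated)
Conditions: 2, TsOH (cat.), toluene, reflux (Dean–Stark); then 3, THF, 40 °C; then 10% aq. AcOH, rt
Reagents that add atoms: methyl vinyl ketone CC(=O)C=C; water O
Why: d'Angelo-type Michael addition of the more substituted secondary enamine tautomer of imine 4 (aza-ene-like transition state) should place the 3-oxobutyl chain on the face preferred both by the (S)-auxiliary and by axial attack cis to the equatorial isopropenyl group (matched pair), setting the quaternary centre as R; hydrolysis returns the auxiliary.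

**Step 2**
Reactants: 6 diketone
Product: 7 (6R)-6-methyl-6-(3-oxobutyl)-3-(propan-2-yl)cyclohex-2-en-1-one
Conditions: RhCl3·3H2O (5 mol %), EtOH, 80 °C
Reagents that add atoms: none
Why: RhCl3-catalysed olefin isomerisation (metal hydride addition–elimination) should move the isopropenyl double bond into conjugation with the ring ketone, the trisubstituted enone being the thermodynamic sink as in the dihydrocarvone-to-carvenone isomerisation; the quaternary centre is untouched and the former isopropenyl stereocentre is erased on purpose.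

**Step 3**
Reactants: 7 enone diketone
Product: 8 5β-hydroxy-15-noreudesm-6-en-3-one (cis-fused ketol)
Conditions: LiN(iPr)2 (1.1 equiv), THF, −78 °C; AcOH, −78 °C
Reagents that add atoms: none
Why: kinetic deprotonation of the methyl ketone and intramolecular aldol addition (6-enolexo-exo-trig) to the enone carbonyl should give the Robinson-type cis-ketol, in which the new C4–C5 bond is cis to C10–C1 and the angular hydroxyl is therefore cis to the angular methyl (new stereocentre C5).

**Step 4**
Reactants: 8 ketol
Product: 9 5β-hydroxy-15-noreudesma-1,6-dien-3-one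
Conditions: LiN(iPr)2 (2.3 equiv), THF, −78 °C; then PhS(Cl)=N-t-Bu, −78 °C
Reagents that add atoms: none
Why: Mukaiyama dehydrogenation: the kinetic C2 lithium enolate (formed beside the lithium alkoxide) is sulfenylated by N-tert-butylbenzenesulfinimidoyl chloride and the adduct undergoes syn-elimination to the enone; only the C1–C2 bond can be desaturated because C5 bears no hydrogen.

**Step 5**
Reactants: 9 dienone ketol
Product: 11 5β,6β,7β-trihydroxy-15-noreudesm-1-en-3-one, via osmate ester 10 (not isolated)
Conditions: OsO4 (1.05 equiv), TMEDA, CH2Cl2, −78 °C; then aq. Na2SO3, THF, 40 °C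
Reagents that add atoms: osmium tetroxide O=[Os](=O)(=O)=O
Why: Donohoe hydrogen-bond-directed dihydroxylation: the angular C5 hydroxyl should deliver the OsO4–TMEDA complex to the β-face of the electron-rich C6=C7 bond, giving the all-cis triol (new stereocentres C6 and C7), while the electron-poor enone double bond is not attacked at −78 °C.

**Step 6**
Reactants: 11 triol
Product: 12 5β,7β-dihydroxy-6β-(methanesulfonyloxy)-15-noreudesm-1-en-3-one
Conditions: MsCl, Et3N, CH2Cl2, −20 to 0 °C
Reagents that add atoms: methanesulfonyl chloride CS(=O)(=O)Cl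
Why: sulfonylation should occur only at the single secondary hydroxyl; the two tertiary hydroxyls do not react, and being cis they cannot displace the mesylate as an epoxide.

**Step 7**
Reactants: 12 mesylate
Product: 13 4β-hydroxy-14-nordauc-9-ene-6,8-dione (1β-CH3, 5α-H, trans-fused)
Conditions: Et2AlCl (3.5 equiv), CH2Cl2, −78 to −20 °C; aq. KNaC4H4O6 work-up
Reagents that add atoms: none
Why: Et2AlCl converts the C5 and C7 hydroxyls into aluminium alkoxides and activates the mesylate, and the C5–C10 ring-fusion bond, antiperiplanar to the equatorial C6–O bond in the chair of ring B (isopropyl and C10 methyl equatorial), migrates from C5 to C6 as the mesylate leaves while C5 becomes the ketone. The closest known reaction types are the organoaluminium-promoted semipinacol (pinacol-type) rearrangement of 2-sulfonyloxy alcohols and the decalin-to-hydroazulene rearrangement of ring-fusion hydroxy sulfonates. No ring is closed by a cyclisation: the one 1,2-shift contracts ring B from six to five members (new C6–C10 bond, the C5–C1 bond of the daucane) and expands ring A from six to seven. The migration terminus is inverted, which places the ring-fusion hydrogen trans to the angular methyl, the migrating quaternary carbon keeps its configuration, and the C7 carbinol (daucane C4) is untouched. The step needs migration of C10 and not of C8, which is also antiperiplanar: this should be secured by the higher migratory aptitude of the fully substituted carbon and the strain of a bond between two fully substituted centres, and epoxide formation is excluded because all three oxygens are cis. The low temperature should keep the aluminium aldolate of the β-hydroxy enone from retro-aldol cleavage.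

**Step 8**
Reactants: 13 ene-dione
Product: 14 14-nordauc-9-ene-4β,6α,8β-triol
Conditions: Me4NBH(OAc)3 (excess), MeCN/AcOH (1:1), −30 °C to rt
Reagents that add atoms: none
Why: Evans–Saksena hydroxyl-directed reduction: boron bound to the C4 hydroxyl should deliver hydride to the β-face of the C6 ketone and give the 1,3-anti diol (6α-OH); the new C6 hydroxyl then directs reduction of the C8 enone carbonyl, so the reaction is driven to the triol, whose C8 configuration is of no consequence.

**Step 9**
Reactants: 14 triol
Product: 15 4β,6α-dihydroxy-14-nordauc-9-en-8-one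
Conditions: MnO2, CH2Cl2, rt
Reagents that add atoms: none
Why: MnO2 oxidation is selective for the allylic C8 carbinol and should restore the enone without touching the C6 and C4 hydroxyls (any material not over-reduced in step 8 converges here).

**Step 10**
Reactants: 15 hydroxy enone
Product: 16 4β,6α,9α,10α-tetrahydroxy-14-nordaucan-8-one
Conditions: OsO4 (5 mol %), NMO, citric acid, t-BuOH/H2O, rt
Reagents that add atoms: N-methylmorpholine N-oxide C[N+]1([O-])CCOCC1; water O
Why: Upjohn dihydroxylation under citric acid buffering (suited to electron-poor alkenes) should add to the C9=C10 bond from the α-face, anti to the pseudoaxial angular methyl on C1, setting C9 and C10 as the cis-α-diol.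

**Step 11**
Reactants: 16 tetraol ketone
Product: 17 4β,6α-dihydroxy-9α,10α-(isopropylidenedioxy)-14-nordaucan-8-one
Conditions: Me2C(OMe)2, PPTS (cat.), acetone, rt
Reagents that add atoms: 2,2-dimethoxypropane COC(C)(C)OC
Why: acetonide formation should take place on the cis-1,2-diol (five-membered dioxolane) far faster than on the anti-1,3-diol that contains the tertiary C4 hydroxyl.

**Step 12**
Reactants: 17 acetonide ketone
Product: 18 9α,10α-(isopropylidenedioxy)dauc-8(14)-ene-4β,6α-diol
Conditions: Zn, CH2Br2, TiCl4 (reagent preformed in THF), CH2Cl2, 0 °C to rt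
Reagents that add atoms: dibromomethane BrCBr
Why: Takai–Lombardo methylenation uses a non-basic gem-dizinc reagent, so the ketone should be converted to the exocyclic alkene without retro-aldol cleavage of the β-hydroxy ketone; free hydroxyls are tolerated with excess reagent.

**Step 13**
Reactants: 18 diol; 19 3-methylbutanoic anhydride
Product: 20 6α-(3-methylbutanoyloxy)-9α,10α-(isopropylidenedioxy)dauc-8(14)-en-4β-ol
Conditions: 19, DMAP, Et3N, CH2Cl2, rt
Reagents that add atoms: 3-methylbutanoic anhydride CC(C)CC(=O)OC(=O)CC(C)C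
Why: DMAP-catalysed acylation should occur only at the single secondary hydroxyl; the tertiary C4 hydroxyl is inert under these conditions.

**Step 14**
Reactants: 20 ester acetonide
Product: 21 6α-(3-methylbutanoyloxy)dauc-8(14)-ene-4β,9α,10α-triol (CNP0204264.1)
Conditions: AcOH/H2O (4:1), 45 °C
Reagents that add atoms: none
Why: mild acidic hydrolysis of the acetonide should free the 9,10-diol while the ester, the tertiary alcohol and the allylic alcohol survive.

**Compound list**

1 | (+)-dihydrocarvone, (2R,5R)-2-methyl-5-(prop-1-en-2-yl)cyclohexan-1-one (major epimer) | C[C@@H]1CC[C@H](CC1=O)C(C)=C | starting material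
2 | (S)-1-phenylethylamine | C[C@H](N)c1ccccc1 | starting material
3 | methyl vinyl ketone | CC(=O)C=C | starting material
4 | imine of 1 with 2 | C[C@H](N=C1C[C@H](C(C)=C)CCC1C)c1ccccc1 | intermediate
5 | keto imine (Michael adduct before hydrolysis) | C[C@H](N=C1C[C@H](C(C)=C)CC[C@]1(C)CCC(C)=O)c1ccccc1 | intermediate
6 | (2R,5R)-2-methyl-2-(3-oxobutyl)-5-(prop-1-en-2-yl)cyclohexan-1-one | C1[C@](C)(CCC(C)=O)C(=O)C[C@H](C(C)=C)C1 | intermediate
7 | (6R)-6-methyl-6-(3-oxobutyl)-3-(propan-2-yl)cyclohex-2-en-1-one | C1[C@](C)(CCC(C)=O)C(=O)C=C(C(C)C)C1 | intermediate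
8 | 5β-hydroxy-15-noreudesm-6-en-3-one (cis-fused) | C1[C@](C)(CCC(=O)C2)[C@@]2(O)C=C(C(C)C)C1 | intermediate
9 | 5β-hydroxy-15-noreudesma-1,6-dien-3-one | C1[C@](C)(C=CC(=O)C2)[C@@]2(O)C=C(C(C)C)C1 | intermediate
10 | cyclic 6,7-osmate ester of 11 (hexavalent osmium, TMEDA chelate) | CN(C)CCN(C)C.C1[C@](C)(C=CC(=O)C2)[C@@]2(O)[C@@H](O3)[C@](O[Os]3(=O)=O)(C(C)C)C1 | intermediate
11 | 5β,6β,7β-trihydroxy-15-noreudesm-1-en-3-one (7α-isopropyl) | C1[C@](C)(C=CC(=O)C2)[C@@]2(O)[C@@H](O)[C@](O)(C(C)C)C1 | intermediate
12 | 5β,7β-dihydroxy-6β-(methanesulfonyloxy)-15-noreudesm-1-en-3-one | C1[C@](C)(C=CC(=O)C2)[C@@]2(O)[C@@H](OS(C)(=O)=O)[C@](O)(C(C)C)C1 | intermediate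
13 | 4β-hydroxy-14-nordauc-9-ene-6,8-dione | O=C1CC(=O)[C@@H]2[C@](C)(CC[C@@]2(O)C(C)C)C=C1 | intermediate
14 | 14-nordauc-9-ene-4β,6α,8β-triol | O[C@H]1C[C@H](O)[C@@H]2[C@](C)(CC[C@@]2(O)C(C)C)C=C1 | intermediate
15 | 4β,6α-dihydroxy-14-nordauc-9-en-8-one | O=C1C[C@H](O)[C@@H]2[C@](C)(CC[C@@]2(O)C(C)C)C=C1 | intermediate
16 | 4β,6α,9α,10α-tetrahydroxy-14-nordaucan-8-one | O=C1C[C@H](O)[C@@H]2[C@](C)(CC[C@@]2(O)C(C)C)[C@H](O)[C@@H]1O | intermediate
17 | 4β,6α-dihydroxy-9α,10α-(isopropylidenedioxy)-14-nordaucan-8-one | O=C1C[C@H](O)[C@@H]2[C@](C)(CC[C@@]2(O)C(C)C)[C@H](OC(C)(C)O3)[C@@H]13 | intermediate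
18 | 9α,10α-(isopropylidenedioxy)dauc-8(14)-ene-4β,6α-diol | C=C1C[C@H](O)[C@@H]2[C@](C)(CC[C@@]2(O)C(C)C)[C@H](OC(C)(C)O3)[C@@H]13 | intermediate
19 | 3-methylbutanoic (isovaleric) anhydride | CC(C)CC(=O)OC(=O)CC(C)C | starting material
20 | 6α-(3-methylbutanoyloxy)-9α,10α-(isopropylidenedioxy)dauc-8(14)-en-4β-ol | C=C1C[C@H](OC(=O)CC(C)C)[C@@H]2[C@](C)(CC[C@@]2(O)C(C)C)[C@H](OC(C)(C)O3)[C@@H]13 | intermediate
21 | 6α-(3-methylbutanoyloxy)dauc-8(14)-ene-4β,9α,10α-triol (CNP0204264.1) | C=C1C[C@H](OC(=O)CC(C)C)[C@@H]2[C@](C)(CC[C@@]2(O)C(C)C)[C@H](O)[C@@H]1O | target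

**Step count and risks**

Total step count: 14. Longest linear sequence: 14 steps, from (+)-dihydrocarvone.

Step 7 (key shift) is the most likely to fail. The C7 alkoxide may push the equally antiperiplanar C8 instead of C10 (contraction of ring B with an exocyclic isobutyryl group), or the β-alkoxy enone may open ring A by retro-aldol cleavage before the shift; the carbonyl at C3 also weakens the C5 oxygen as donor. The fallback sets out from 11 and carries the C3 carbonyl through the shift as a protected alcohol. Luche reduction (NaBH4, CeCl3·7H2O, MeOH, −78 °C) should give 15-noreudesm-1-ene-3α,5β,6β,7β-tetraol F1 (either C3 epimer serves). TBSCl/imidazole silylates the unhindered allylic hydroxyl to give the silyl ether F2, and MsCl/Et3N gives the 6β-mesylate F3. Et2AlCl then gives the hydroazulenone F4, which now has a single ketone and no β-carbonyl on the donor side. Me4NBH(OAc)3 gives the 4β,6α-diol F5, Bu4NF gives the 8-epimeric triol F6, and MnO2 returns to the route at 15.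

Step 2 (olefin isomerisation) is second. Acid released from RhCl3 may trigger aldol cyclodehydration of the 1,5-diketone, which would lose the later C5 hydroxyl, or the double bond may stop at the exocyclic isopropylidene stage. The fallback sets out from 6 and masks the methyl ketone first. Ethylene glycol/PPTS (benzene, reflux) should ketalise only the unhindered methyl ketone and give the dioxolane F7. Hydrogen-atom-transfer isomerisation (Co(salen)Cl cat., PhSiH3) gives the isopropylidene ketone F8, and DBU (toluene, 80 °C) conjugates it to the enone ketal F9. PPTS in aqueous acetone returns to the route at 7.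

Step 12 (methylenation) is third. The residual Lewis acidity of the titanium reagent may cause retro-aldol opening of the β-hydroxy ketone, or titanium alkoxide formation at the free hydroxyls may stall the methylenation. The fallback sets out from 17 and switches to a Wittig reaction on a protected substrate. TESCl/imidazole gives the 6α-triethylsilyl ether F10, Ph3P=CH2 (from Ph3PCH3Br and KOtBu, THF, 0 °C) gives the methylene compound F11, and Bu4NF returns to the route at 18.

**Further compounds**

F1 | step 7 | 15-noreudesm-1-ene-3α,5β,6β,7β-tetraol | C1[C@](C)(C=C[C@H](O)C2)[C@@]2(O)[C@@H](O)[C@](O)(C(C)C)C1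
F2 | step 7 | 3α-(tert-butyldimethylsilyloxy)-15-noreudesm-1-ene-5β,6β,7β-triol | C1[C@](C)(C=C[C@H](O[Si](C)(C)C(C)(C)C)C2)[C@@]2(O)[C@@H](O)[C@](O)(C(C)C)C1
F3 | step 7 | 3α-(tert-butyldimethylsilyloxy)-6β-(methanesulfonyloxy)-15-noreudesm-1-ene-5β,7β-diol | C1[C@](C)(C=C[C@H](O[Si](C)(C)C(C)(C)C)C2)[C@@]2(O)[C@@H](OS(C)(=O)=O)[C@](O)(C(C)C)C1
F4 | step 7 | 8α-(tert-butyldimethylsilyloxy)-4β-hydroxy-14-nordauc-9-en-6-one | CC(C)(C)[Si](C)(C)O[C@@H]1CC(=O)[C@@H]2[C@](C)(CC[C@@]2(O)C(C)C)C=C1
F5 | step 7 | 8α-(tert-butyldimethylsilyloxy)-14-nordauc-9-ene-4β,6α-diol | CC(C)(C)[Si](C)(C)O[C@@H]1C[C@H](O)[C@@H]2[C@](C)(CC[C@@]2(O)C(C)C)C=C1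
F6 | step 7 | 14-nordauc-9-ene-4β,6α,8α-triol | O[C@@H]1C[C@H](O)[C@@H]2[C@](C)(CC[C@@]2(O)C(C)C)C=C1
F7 | step 2 | (2R,5R)-2-methyl-2-[2-(2-methyl-1,3-dioxolan-2-yl)ethyl]-5-(prop-1-en-2-yl)cyclohexan-1-one | C1[C@](C)(CCC2(C)OCCO2)C(=O)C[C@H](C(C)=C)C1
F8 | step 2 | (2R)-2-methyl-2-[2-(2-methyl-1,3-dioxolan-2-yl)ethyl]-5-(propan-2-ylidene)cyclohexan-1-one | C1[C@](C)(CCC2(C)OCCO2)C(=O)CC(=C(C)C)C1
F9 | step 2 | (6R)-6-methyl-6-[2-(2-methyl-1,3-dioxolan-2-yl)ethyl]-3-(propan-2-yl)cyclohex-2-en-1-one | C1[C@](C)(CCC2(C)OCCO2)C(=O)C=C(C(C)C)C1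
F10 | step 12 | 4β-hydroxy-9α,10α-(isopropylidenedioxy)-6α-(triethylsilyloxy)-14-nordaucan-8-one | O=C1C[C@H](O[Si](CC)(CC)CC)[C@@H]2[C@](C)(CC[C@@]2(O)C(C)C)[C@H](OC(C)(C)O3)[C@@H]13
F11 | step 12 | 9α,10α-(isopropylidenedioxy)-6α-(triethylsilyloxy)dauc-8(14)-en-4β-ol | C=C1C[C@H](O[Si](CC)(CC)CC)[C@@H]2[C@](C)(CC[C@@]2(O)C(C)C)[C@H](OC(C)(C)O3)[C@@H]13
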